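## Retrosynthetic overview

Carotenoid locants are used: ring A (C1–C6) carries the C7≡C8 alkyne, the chain runs C7–C15 then C15'–C7', and ring B is C1'–C6'.

1. The target comes from its tetrasilyl ether by fluoride desilylation. The tetrasilyl ether is cut at C12'–C13' into a ring A polyenyne with a propynyl terminus (C24) and a ring B terminal dienyne (C16). They are joined by a titanium-mediated reductive alkyne–alkyne cross-coupling that also creates the C11'=C12' and C13'=C14' E-alkenes.
2. Enabling feature: in the (E,E)-diene C11'H=C12'H–C13'(CH3)=C14'H, C12' bears only H and C13' only a methyl group. This is the protonolysis product of a titanacyclopentadiene built head-to-head from a terminal alkyne (C11'≡C12'H) and a methyl-capped alkyne (C13'≡C14'). The only other alkyne, C7≡C8 at ring A, is shielded by C6, the C1 gem-dimethyl group and the C9 methyl group.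
3. The ring A polyenyne comes from a common enol triflate by Sonogashira coupling with (E)-3-methylpent-2-en-4-yn-1-ol, then two Horner–Wadsworth–Emmons extensions. The ring B dienyne comes from the same triflate by Stille coupling with the dienylstannane made from the same enynol, then oxidation and Colvin homologation.
4. The common triflate comes from ketoisophorone: asymmetric transfer hydrogenation sets C3, anti conjugate borylation–oxidation sets C4 (trans diol), and enol triflation creates C5=C6.
5. Ring order: no ring is closed in the route. Ring A and ring B are both the six-membered carbocycle of ketoisophorone, functionalised once and then used twice.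

Key step: step 16

Abbreviations in names: TBS = tert-butyldimethylsilyl; Q = (3S,4S)-3,4-bis[(tert-butyldimethylsilyl)oxy]-2,6,6-trimethylcyclohex-1-en-1-yl.

Assumption: the C5 cyano phosphonate of step 8 is used as its (2E) isomer; the commercial E/Z mixture equilibrates under the basic conditions and any 13Z product is removed by chromatography.

## Route

Step 1
Reactants: 1 ketoisophorone (2,6,6-trimethylcyclohex-2-ene-1,4-dione)
Product: 2 (4S)-4-hydroxy-2,6,6-trimethylcyclohex-2-en-1-one
Conditions: RuCl[(S,S)-TsDPEN](p-cymene) (cat.), i-PrOH, rt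
Reagents that add atoms: none
Why: Noyori asymmetric transfer hydrogenation should reduce only the unhindered C4 carbonyl (C1 is shielded by the quaternary carbon and the methyl-bearing alkene carbon) and set the new carbinol centre as S by catalyst control, the alkene flank taking the aryl role of the usual model, the enantiomeric catalyst being used should the sense prove opposite.

Step 2
Reactants: 2 (4S)-4-hydroxy-2,6,6-trimethylcyclohex-2-en-1-one
Product: 3 (4S)-4-[(tert-butyldimethylsilyl)oxy]-2,6,6-trimethylcyclohex-2-en-1-one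
Conditions: TBSCl, imidazole, DMF, rt
Reagents that add atoms: tert-butyldimethylsilyl chloride, CC(C)(C)[Si](C)(C)Cl
Why: Standard imidazole-mediated silylation of the secondary allylic alcohol; the stereocentre is not involved.

Step 3
Reactants: 3 (4S)-4-[(tert-butyldimethylsilyl)oxy]-2,6,6-trimethylcyclohex-2-en-1-one
Product: 5 (2S,3S,4S)-4-[(tert-butyldimethylsilyl)oxy]-3-hydroxy-2,6,6-trimethylcyclohexan-1-one, via β-boryl ketone 4 (not isolated)
Conditions: CuCl (cat.), DPEphos (cat.), NaOt-Bu (cat.), B2pin2, MeOH, THF, rt; then NaBO3·4H2O, THF/H2O, rt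
Reagents that add atoms: bis(pinacolato)diboron, CC1(C)OB(OC1(C)C)B1OC(C)(C)C(C)(C)O1 (boron of 4); sodium perborate, [Na+].[O-]OB=O (oxygen of 5)
Why: Copper-catalysed conjugate borylation followed by stereoretentive perborate oxidation should place the boryl group, and hence the hydroxyl, on the β-carbon anti to the neighbouring silyloxy group (substrate control), which sets the trans relationship of the future C3 and C4 oxygens; the α-methyl centre is expected mainly trans and is erased in step 5.

Step 4
Reactants: 5 (2S,3S,4S)-4-[(tert-butyldimethylsilyl)oxy]-3-hydroxy-2,6,6-trimethylcyclohexan-1-one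
Product: 6 (2S,3S,4S)-3,4-bis[(tert-butyldimethylsilyl)oxy]-2,6,6-trimethylcyclohexan-1-one
Conditions: TBSOTf, 2,6-lutidine, CH2Cl2, −78 to 0 °C
Reagents that add atoms: tert-butyldimethylsilyl trifluoromethanesulfonate, CC(C)(C)[Si](C)(C)OS(=O)(=O)C(F)(F)F
Why: Silyl triflate/lutidine silylation of the hindered β-hydroxy ketone is fast at low temperature and non-basic enough to avoid retro-aldol cleavage or dehydration.

Step 5
Reactants: 6 (2S,3S,4S)-3,4-bis[(tert-butyldimethylsilyl)oxy]-2,6,6-trimethylcyclohexan-1-one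
Product: 7 (3S,4S)-3,4-bis[(tert-butyldimethylsilyl)oxy]-2,6,6-trimethylcyclohex-1-en-1-yl trifluoromethanesulfonate
Conditions: KHMDS, THF, −78 °C; then PhNTf2, −78 to 0 °C; aq. NH4Cl
Reagents that add atoms: N-phenylbis(trifluoromethanesulfonimide), O=S(=O)(N(c1ccccc1)S(=O)(=O)C(F)(F)F)C(F)(F)F
Why: The ketone has a single α-hydrogen (the other α-carbon is quaternary), so enolate O-triflation (enol triflate formation) can only give the tetrasubstituted C5=C6 triflate, and trapping at −78 °C should outrun β-elimination of the poor silyloxy leaving group.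

Step 6
Reactants: 7 (3S,4S)-3,4-bis[(tert-butyldimethylsilyl)oxy]-2,6,6-trimethylcyclohex-1-en-1-yl trifluoromethanesulfonate; 8 (2E)-3-methylpent-2-en-4-yn-1-ol
Product: 9 (2E)-5-Q-3-methylpent-2-en-4-yn-1-ol
Conditions: Pd(PPh3)4 (cat.), CuI (cat.), i-Pr2NH, DMF, rt
Reagents that add atoms: none
Why: Sonogashira coupling of the enol triflate with the terminal alkyne forms the C6–C7 bond of the 7,8-didehydro end group; the (E)-alkene and the free hydroxyl are tolerated.

Step 7
Reactants: 9 (2E)-5-Q-3-methylpent-2-en-4-yn-1-ol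
Product: 10 (2E)-5-Q-3-methylpent-2-en-4-ynal
Conditions: MnO2, CH2Cl2, rt
Reagents that add atoms: none
Why: MnO2 oxidises the primary allylic alcohol selectively to the enal without touching silyl ethers or the alkyne and with retention of the C9=C10 geometry.

Step 8
Reactants: 10 (2E)-5-Q-3-methylpent-2-en-4-ynal; 11 diethyl [(2E)-3-cyano-2-methylprop-2-en-1-yl]phosphonate
Product: 12 (2E,4E,6E)-9-Q-3,7-dimethylnona-2,4,6-trien-8-ynenitrile
Conditions: NaHMDS, THF, −78 to 0 °C
Reagents that add atoms: none
Why: Horner–Wadsworth–Emmons olefination with the stabilised allylic phosphonate anion should form the C11=C12 alkene with E selectivity, the C13=C14 geometry being carried by the reagent.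

Step 9
Reactants: 12 (2E,4E,6E)-9-Q-3,7-dimethylnona-2,4,6-trien-8-ynenitrile
Product: 14 (2E,4E,6E)-9-Q-3,7-dimethylnona-2,4,6-trien-8-ynal, via N-aluminyl aldimine 13 (not isolated)
Conditions: DIBAL-H, toluene, −78 °C; then wet silica gel, 0 °C
Reagents that add atoms: water, O
Why: DIBAL-H adds once to the conjugated nitrile to give aldimine 13, which resists further hydride at low temperature and is hydrolysed to the aldehyde on work-up (nitrile half-reduction as used for retinal-type polyenals); silyl ethers and the alkyne are untouched.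

Step 10
Reactants: 15 1-bromobut-2-yne
Product: 16 diethyl but-2-yn-1-ylphosphonate
Conditions: P(OEt)3, neat, 120 °C
Reagents that add atoms: triethyl phosphite, CCOP(OCC)OCC
Why: Michaelis–Arbuzov reaction at the primary propargylic bromide (SN2 by phosphorus, then dealkylation by bromide) gives the propargylic phosphonate.

Step 11
Reactants: 14 (2E,4E,6E)-9-Q-3,7-dimethylnona-2,4,6-trien-8-ynal; 16 diethyl but-2-yn-1-ylphosphonate
Product: 17 (3E,5E,7E,9E)-1-Q-3,7-dimethyltrideca-3,5,7,9-tetraene-1,11-diyne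
Conditions: NaHMDS, THF, −78 to 0 °C
Reagents that add atoms: none
Why: Horner–Wadsworth–Emmons olefination of the propargylic phosphonate anion at its α-carbon should give the (E)-C15=C15' enyne and install the propynyl terminus C14'≡C13'–CH3.

Step 12
Reactants: 8 (2E)-3-methylpent-2-en-4-yn-1-ol
Product: 18 (2E,4E)-3-methyl-5-(tributylstannyl)penta-2,4-dien-1-ol
Conditions: Bu3SnH, PdCl2(PPh3)2 (cat.), THF, 0 °C
Reagents that add atoms: tributyltin hydride, CCCC[SnH](CCCC)CCCC
Why: Palladium-catalysed hydrostannation adds H and Sn syn across the terminal alkyne with tin on the terminal carbon (the internal carbon is flanked by the fully substituted alkene carbon), giving the (E)-stannane; any internal regioisomer is removed by chromatography.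

Step 13
Reactants: 7 (3S,4S)-3,4-bis[(tert-butyldimethylsilyl)oxy]-2,6,6-trimethylcyclohex-1-en-1-yl trifluoromethanesulfonate; 18 (2E,4E)-3-methyl-5-(tributylstannyl)penta-2,4-dien-1-ol
Product: 19 (2E,4E)-5-Q-3-methylpenta-2,4-dien-1-ol
Conditions: Pd2(dba)3 (tris(dibenzylideneacetone)dipalladium, cat.), AsPh3, NMP, 50 °C
Reagents that add atoms: none
Why: Stille coupling of the hindered tetrasubstituted enol triflate (soft arsine ligand in a polar solvent, as used for trimethylcyclohexenyl triflates) forms the C6'–C7' bond with retention of the dienyl geometry; the free allylic alcohol is tolerated.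

Step 14
Reactants: 19 (2E,4E)-5-Q-3-methylpenta-2,4-dien-1-ol
Product: 20 (2E,4E)-5-Q-3-methylpenta-2,4-dienal
Conditions: MnO2, CH2Cl2, rt
Reagents that add atoms: none
Why: Selective MnO2 oxidation of the primary allylic alcohol to the dienal, with retention of both alkene geometries.

Step 15
Reactants: 20 (2E,4E)-5-Q-3-methylpenta-2,4-dienal
Product: 21 (1E,3E)-1-Q-3-methylhexa-1,3-dien-5-yne
Conditions: TMSCHN2, n-BuLi, THF, −78 °C to rt; H2O
Reagents that add atoms: (trimethylsilyl)diazomethane, C[Si](C)(C)C=[N+]=[N-]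
Why: Colvin rearrangement with lithiated (trimethylsilyl)diazomethane converts the aldehyde into the one-carbon-longer terminal alkyne under aprotic conditions, so no nucleophile adds to the dienal in a conjugate sense.

Step 16
Reactants: 17 (3E,5E,7E,9E)-1-Q-3,7-dimethyltrideca-3,5,7,9-tetraene-1,11-diyne; 21 (1E,3E)-1-Q-3-methylhexa-1,3-dien-5-yne
Product: 24 (3S,4S,3'S,4'S)-3,4,3',4'-tetrakis[(tert-butyldimethylsilyl)oxy]-7,8-didehydro-β,β-carotene, via titanacyclopropene 22 (not isolated), via titanacyclopentadiene 23 (not isolated)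
Conditions: 17, Ti(O-i-Pr)4 (1.1 equiv), i-PrMgCl (2.2 equiv), Et2O, −78 to −50 °C; then 21 (1.2 equiv), −50 °C; then H2O, −50 °C to rt
Reagents that add atoms: none
Why: Proposed new method: (η2-propene)Ti(O-i-Pr)2, a divalent titanium equivalent made in the flask, exchanges propene for the unhindered methyl-capped C13'≡C14' alkyne of 17 to give titanacyclopropene 22, the terminal alkyne of 21 then inserts into the less hindered Ti–C13' bond with its unsubstituted carbon C12' forming the new C12'–C13' bond, and the two Ti–C bonds of the resulting titanacyclopentadiene 23 are protonated with retention by water. The closest known reaction type is the titanium alkoxide-mediated (Sato-type) cross-coupling of an internal alkyne–titanium complex with a terminal alkyne through a titanacyclopentadiene, and metallacycle-mediated reductive alkyne–alkyne cross-coupling in general; its use on conjugated polyenynes to make a carotenoid diene junction is the untested part. No ring of the target is closed: the only ring formed is the transient five-membered titanacycle of 23, closed by migratory insertion (formal oxidative cyclisation of two alkynes at titanium) and opened again on hydrolysis. No sp3 stereocentre is created; the E geometry of both C11'=C12' and C13'=C14' follows from the two syn-carbometalations fixed in the titanacycle and the stereoretentive protonolysis. The step needs site selectivity (C13'≡C14' over C7≡C8 and over the polyene, secured because C7≡C8 is flanked by the fully substituted C6 with its gem-dimethyl neighbour and by the methyl-bearing C9, and because alkenes bind this reagent far less well than alkynes), regioselectivity (alkenyl substituents prefer the positions α to titanium, so the methyl-bearing C13' and the CH carbon C12' become the joined β-carbons) and cross- over homo-coupling (secured by forming 22 completely before 21 is added).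

Step 17
Reactants: 24 (3S,4S,3'S,4'S)-3,4,3',4'-tetrakis[(tert-butyldimethylsilyl)oxy]-7,8-didehydro-β,β-carotene
Product: 25 (3S,4S,3'S,4'S)-7,8-didehydro-β,β-carotene-3,4,3',4'-tetrol (CNP0343957.1)
Conditions: TBAF, THF, rt, dark, argon
Reagents that add atoms: none
Why: Fluoride-mediated desilylation should remove all four silyl ethers under non-acidic conditions that leave the acid-labile allylic C4 and C4' carbinols and the polyenyne untouched.

## Compound list

1 | ketoisophorone (2,6,6-trimethylcyclohex-2-ene-1,4-dione) | CC1=CC(=O)CC(C)(C)C1=O | starting material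
2 | (4S)-4-hydroxy-2,6,6-trimethylcyclohex-2-en-1-one | CC1=C[C@@H](O)CC(C)(C)C1=O | intermediate
3 | (4S)-4-[(tert-butyldimethylsilyl)oxy]-2,6,6-trimethylcyclohex-2-en-1-one | CC1=C[C@@H](O[Si](C)(C)C(C)(C)C)CC(C)(C)C1=O | intermediate
4 | (2S,3S,4S)-4-[(tert-butyldimethylsilyl)oxy]-2,6,6-trimethyl-3-(4,4,5,5-tetramethyl-1,3,2-dioxaborolan-2-yl)cyclohexan-1-one (boryl trans to silyloxy) | C[C@@H]1C(=O)C(C)(C)C[C@H](O[Si](C)(C)C(C)(C)C)[C@H]1B1OC(C)(C)C(C)(C)O1 | intermediate (not isolated)
5 | (2S,3S,4S)-4-[(tert-butyldimethylsilyl)oxy]-3-hydroxy-2,6,6-trimethylcyclohexan-1-one (the C2 epimer serves equally) | C[C@@H]1C(=O)C(C)(C)C[C@H](O[Si](C)(C)C(C)(C)C)[C@H]1O | intermediate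
6 | (2S,3S,4S)-3,4-bis[(tert-butyldimethylsilyl)oxy]-2,6,6-trimethylcyclohexan-1-one | C[C@@H]1C(=O)C(C)(C)C[C@H](O[Si](C)(C)C(C)(C)C)[C@H]1O[Si](C)(C)C(C)(C)C | intermediate
7 | (3S,4S)-3,4-bis[(tert-butyldimethylsilyl)oxy]-2,6,6-trimethylcyclohex-1-en-1-yl trifluoromethanesulfonate | CC1=C(OS(=O)(=O)C(F)(F)F)C(C)(C)C[C@H](O[Si](C)(C)C(C)(C)C)[C@H]1O[Si](C)(C)C(C)(C)C | intermediate
8 | (2E)-3-methylpent-2-en-4-yn-1-ol | C#C/C(C)=C/CO | starting material
9 | (2E)-5-Q-3-methylpent-2-en-4-yn-1-ol | CC1=C(C#C/C(C)=C/CO)C(C)(C)C[C@H](O[Si](C)(C)C(C)(C)C)[C@H]1O[Si](C)(C)C(C)(C)C | intermediate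
10 | (2E)-5-Q-3-methylpent-2-en-4-ynal | CC1=C(C#C/C(C)=C/C=O)C(C)(C)C[C@H](O[Si](C)(C)C(C)(C)C)[C@H]1O[Si](C)(C)C(C)(C)C | intermediate
11 | diethyl [(2E)-3-cyano-2-methylprop-2-en-1-yl]phosphonate | CCOP(=O)(OCC)C/C(C)=C/C#N | starting material
12 | (2E,4E,6E)-9-Q-3,7-dimethylnona-2,4,6-trien-8-ynenitrile | CC1=C(C#C/C(C)=C/C=C/C(C)=C/C#N)C(C)(C)C[C@H](O[Si](C)(C)C(C)(C)C)[C@H]1O[Si](C)(C)C(C)(C)C | intermediate
13 | N-(diisobutylaluminyl) aldimine of 14 | CC1=C(C#C/C(C)=C/C=C/C(C)=C/C=N[Al](CC(C)C)CC(C)C)C(C)(C)C[C@H](O[Si](C)(C)C(C)(C)C)[C@H]1O[Si](C)(C)C(C)(C)C | intermediate (not isolated)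
14 | (2E,4E,6E)-9-Q-3,7-dimethylnona-2,4,6-trien-8-ynal | CC1=C(C#C/C(C)=C/C=C/C(C)=C/C=O)C(C)(C)C[C@H](O[Si](C)(C)C(C)(C)C)[C@H]1O[Si](C)(C)C(C)(C)C | intermediate
15 | 1-bromobut-2-yne | CC#CCBr | starting material
16 | diethyl but-2-yn-1-ylphosphonate | CC#CCP(=O)(OCC)OCC | intermediate
17 | (3E,5E,7E,9E)-1-Q-3,7-dimethyltrideca-3,5,7,9-tetraene-1,11-diyne (ring A polyenyne) | CC1=C(C#C/C(C)=C/C=C/C(C)=C/C=C/C#CC)C(C)(C)C[C@H](O[Si](C)(C)C(C)(C)C)[C@H]1O[Si](C)(C)C(C)(C)C | intermediate
18 | (2E,4E)-3-methyl-5-(tributylstannyl)penta-2,4-dien-1-ol | CCCC[Sn](CCCC)(CCCC)/C=C/C(C)=C/CO | intermediate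
19 | (2E,4E)-5-Q-3-methylpenta-2,4-dien-1-ol | CC1=C(/C=C/C(C)=C/CO)C(C)(C)C[C@H](O[Si](C)(C)C(C)(C)C)[C@H]1O[Si](C)(C)C(C)(C)C | intermediate
20 | (2E,4E)-5-Q-3-methylpenta-2,4-dienal | CC1=C(/C=C/C(C)=C/C=O)C(C)(C)C[C@H](O[Si](C)(C)C(C)(C)C)[C@H]1O[Si](C)(C)C(C)(C)C | intermediate
21 | (1E,3E)-1-Q-3-methylhexa-1,3-dien-5-yne (ring B dienyne) | CC1=C(/C=C/C(C)=C/C#C)C(C)(C)C[C@H](O[Si](C)(C)C(C)(C)C)[C@H]1O[Si](C)(C)C(C)(C)C | intermediate
22 | titanacyclopropene: Ti(O-i-Pr)2 bound to C13' and C14' of 17 | CC1=C(C#C/C(C)=C/C=C/C(C)=C/C=C/C2=C(C)[Ti]2(OC(C)C)OC(C)C)C(C)(C)C[C@H](O[Si](C)(C)C(C)(C)C)[C@H]1O[Si](C)(C)C(C)(C)C | intermediate (not isolated)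
23 | 1,1-diisopropoxytitanacyclopentadiene Ti–C14'=C13'(CH3)–C12'H=C11'–Ti carrying the ring A polyenynyl group on C14' and the ring B dienyl group on C11' | CC1=C(C#C/C(C)=C/C=C/C(C)=C/C=C/C2=C(C)C=C(/C=C(C)/C=C/C3=C(C)[C@H](O[Si](C)(C)C(C)(C)C)[C@@H](O[Si](C)(C)C(C)(C)C)CC3(C)C)[Ti]2(OC(C)C)OC(C)C)C(C)(C)C[C@H](O[Si](C)(C)C(C)(C)C)[C@H]1O[Si](C)(C)C(C)(C)C | intermediate (not isolated)
24 | (3S,4S,3'S,4'S)-3,4,3',4'-tetrakis[(tert-butyldimethylsilyl)oxy]-7,8-didehydro-β,β-carotene | CC1=C(C#C/C(C)=C/C=C/C(C)=C/C=C/C=C(C)/C=C/C=C(C)/C=C/C2=C(C)[C@H](O[Si](C)(C)C(C)(C)C)[C@@H](O[Si](C)(C)C(C)(C)C)CC2(C)C)C(C)(C)C[C@H](O[Si](C)(C)C(C)(C)C)[C@H]1O[Si](C)(C)C(C)(C)C | intermediate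
25 | (3S,4S,3'S,4'S)-7,8-didehydro-β,β-carotene-3,4,3',4'-tetrol (CNP0343957.1) | CC1=C(C#C/C(C)=C/C=C/C(C)=C/C=C/C=C(C)/C=C/C=C(C)/C=C/C2=C(C)[C@H](O)[C@@H](O)CC2(C)C)C(C)(C)C[C@H](O)[C@H]1O | target

## Step count and risk assessment

Total step count: 17. Longest linear sequence: 12 steps (steps 1–9, 11, 16, 17).

Steps most likely to fail:

**1. Step 16 (Proposed new method).** Proton transfer from the terminal alkyne to the titanacyclopropene may compete with insertion. Titanium may bind at, or slip along the conjugated system towards, the wrong unsaturation, so that the wrong carbons are joined. Homo-coupling of either alkyne may also compete.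

Fallback, from 17 and 21, returning at 24: hydrozirconation of 17 with Cp2Zr(H)Cl (THF, rt) should add syn across the unhindered C13'≡C14' alkyne with zirconium on the methyl-bearing carbon, giving alkenylzirconocene F1 (not isolated). Iodinolysis (I2, 0 °C) gives (E)-alkenyl iodide F2. Hydrozirconation of 21 gives dienylzirconocene F3 (not isolated), which is coupled with F2 under Pd(PPh3)4 and ZnCl2 (Negishi coupling, zerovalent palladium) to give 24.

**2. Step 5.** β-Elimination of the silyloxy group from the enolate before O-triflation would lose the C4 oxygen. Enolisation of the hindered ketone may also be incomplete.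

Fallback, from 6, returning at 9 and 19: condensation with hydrazine (N2H4·H2O, Et3N, EtOH, reflux) gives hydrazone F4. Barton iodination (I2, tetramethylguanidine, THF, 0 °C) gives cyclohexenyl iodide F5 without an enolate being formed. F5 takes the place of 7 in the Sonogashira coupling of step 6 and the Stille coupling of step 13.

**3. Step 3.** Facial selectivity of the boryl-copper addition next to the silyloxy group may be poor. Retro-aldol cleavage or dehydration of the β-hydroxy ketone may occur during the oxidation.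

Fallback, from 3, returning at 5: Weitz–Scheffer epoxidation (H2O2, NaOH, MeOH, 0 °C) anti to the silyloxy group gives epoxy ketone F6. Reductive cleavage of the α-C–O bond with SmI2 (THF/MeOH, −78 °C) gives β-hydroxy ketone 5 with the C4 oxygen trans to the C3 oxygen.

Further compounds
F1 | step 16 | (E)-alkenylzirconocene chloride from 17 (Cp2ZrCl on C13') | CC1=C(C#C/C(C)=C/C=C/C(C)=C/C=C/C=C(C)/[Zr](Cl)(C2C=CC=C2)C2C=CC=C2)C(C)(C)C[C@H](O[Si](C)(C)C(C)(C)C)[C@H]1O[Si](C)(C)C(C)(C)C
F2 | step 16 | (3E,5E,7E,9E,11E)-12-iodo-1-Q-3,7-dimethyltrideca-3,5,7,9,11-pentaen-1-yne | CC1=C(C#C/C(C)=C/C=C/C(C)=C/C=C/C=C(C)/I)C(C)(C)C[C@H](O[Si](C)(C)C(C)(C)C)[C@H]1O[Si](C)(C)C(C)(C)C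
F3 | step 16 | (1E,3E,5E)-trienylzirconocene chloride from 21 (Cp2ZrCl on C12') | CC1=C(/C=C/C(C)=C/C=C/[Zr](Cl)(C2C=CC=C2)C2C=CC=C2)C(C)(C)C[C@H](O[Si](C)(C)C(C)(C)C)[C@H]1O[Si](C)(C)C(C)(C)C
F4 | step 5 | hydrazone of ketone 6 | C[C@@H]1C(=NN)C(C)(C)C[C@H](O[Si](C)(C)C(C)(C)C)[C@H]1O[Si](C)(C)C(C)(C)C
F5 | step 5 | (3S,4S)-3,4-bis[(tert-butyldimethylsilyl)oxy]-1-iodo-2,6,6-trimethylcyclohex-1-ene | CC1=C(I)C(C)(C)C[C@H](O[Si](C)(C)C(C)(C)C)[C@H]1O[Si](C)(C)C(C)(C)C
F6 | step 3 | 5-[(tert-butyldimethylsilyl)oxy]-1,3,3-trimethyl-7-oxabicyclo[4.1.0]heptan-2-one (epoxide trans to the silyloxy group) | C[C@]12C(=O)C(C)(C)C[C@H](O[Si](C)(C)C(C)(C)C)[C@H]1O2
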